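**Retrosynthetic overview**
1. Target ⇐ hydroxyl-directed epoxidation of a C1 allylic alcohol (oxirane formed last) ⇐ suprafacial 1,3-transposition of a C3 tertiary allylic alcohol.
2. Key disconnection C6–C7: nickel-catalysed electroreductive anti-SN2' alkenylation of a cyclohexadiene monoepoxide (ring fragment) by a 2-bromoallylic triol (side-chain fragment); this joins the halves and sets C6.
3. Side-chain fragment ⇐ L-malic acid (C10 bought; C11 by MeMgBr; C7/C14 from an acetylide; C8 by hydroxyl-directed anti reduction).
4. Ring fragment ⇐ toluene cis-dihydrodiol (C4 and C5 bought): one-pot differential acylation, then singlet-oxygen [4+2] and phosphine deoxygenation to the vinyl epoxide.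
5. Ring order: the carbocycle is bought intact; only the oxirane is built, transiently in the ring fragment and finally in the last step.

Assumption: toluene cis-dihydrodiol, (1S,2R)-3-methylcyclohexa-3,5-diene-1,2-diol, the fermentation product of toluene, is taken as a purchasable chiral building block.
Convention: bisabolane numbering (ring C1–C6, methyl on C3, side chain C7–C11 on C6, C14 = exocyclic methylene). β is the ring face carrying the C4 and C5 oxygens, α the opposite face. The target is 1α-OH, 2α,3α-epoxide, 4β-OAc, 5β-isobutyrate, 6β-side chain, 8S, 10S.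

**Route**

Step 1
Reactants: 1 L-malic acid
Product: 2 (S)-2-(2,2-dimethyl-5-oxo-1,3-dioxolan-4-yl)acetic acid
Conditions: Me2C(OMe)2, TsOH·H2O (1 mol %), 20 °C
Reagents that add atoms: 2,2-dimethoxypropane COC(C)(C)OC
Why: Acid-catalysed dioxolanone formation engages only the α-hydroxy acid unit in the favoured five-membered ring, which differentiates the two carboxyl groups without touching the purchased stereocentre (future C10).

Step 2
Reactants: 2 (S)-2-(2,2-dimethyl-5-oxo-1,3-dioxolan-4-yl)acetic acid
Product: 4 (S)-4-hydroxy-5,5-dimethyloxolan-2-one, via dihydroxy acid 3 (not isolated)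
Conditions: MeMgBr (5 equiv), THF, −20 → 20 °C; then 2 M HCl to pH 2, 20 °C
Reagents that add atoms: methylmagnesium bromide C[Mg]Br
Why: Grignard addition in which the magnesium carboxylate is inert while the dioxolanone (an activated ester) takes up two methyl groups with loss of acetone, after which acidification closes the γ-lactone through the new tertiary hydroxyl; the stereocentre is not involved.

Step 3
Reactants: 4 (S)-4-hydroxy-5,5-dimethyloxolan-2-one
Product: 5 (S)-5,6-dihydroxy-6-methylhept-1-yn-3-one
Conditions: HC≡CMgBr (3 equiv), THF, −78 → −20 °C; AcOH, −78 °C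
Reagents that add atoms: ethynylmagnesium bromide C#C[Mg]Br
Why: Mono-addition of an alkynyl Grignard reagent to a γ-lactone, in which the magnesium lactolate is stable at low temperature and blocks a second addition, and the acidic quench frees the β-hydroxy ynone (in equilibrium with its cyclic hemiketal).

Step 4
Reactants: 5 (S)-5,6-dihydroxy-6-methylhept-1-yn-3-one
Product: 6 (3S,5S)-6-methylhept-1-yne-3,5,6-triol
Conditions: Me4NBH(OAc)3 (5 equiv), MeCN/AcOH 1:1, −30 °C
Reagents that add atoms: none
Why: Evans–Saksena directed reduction, in which the secondary hydroxyl (future C10) exchanges onto boron and delivers hydride through a chair six-membered transition state to give the 1,3-anti diol, setting C8 (S) from the purchased centre.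

Step 5
Reactants: 6 (3S,5S)-6-methylhept-1-yne-3,5,6-triol
Product: 8 (3S,5S)-2-bromo-6-methylhept-1-ene-3,5,6-triol, via alkenylstannane 7 (not isolated)
Conditions: Bu3SnH (1.1 equiv), Mo(CO)3(CNtBu)3 (2 mol %), hydroquinone, THF, 55 °C; then Br2 (1.05 equiv), CH2Cl2, −78 °C
Reagents that add atoms: bromine BrBr; tributyltin hydride CCCC[SnH](CCCC)CCCC (its tin is carried only in 7 and leaves again as Bu3SnBr)
Why: Molybdenum-catalysed hydrostannation of propargylic alcohols gives the internal (α) alkenylstannane and bromodestannylation is an ipso substitution, so the 2-bromo-1-alkene forms without touching either stereocentre.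

Step 6
Reactants: 9 (1S,2R)-3-methylcyclohexa-3,5-diene-1,2-diol (toluene cis-dihydrodiol)
Product: 11 (1S,6R)-6-acetoxy-5-methylcyclohexa-2,4-dien-1-yl 2-methylpropanoate, via monoisobutyrate 10 (not isolated)
Conditions: iPrCOCl (1.05 equiv), 2,4,6-collidine, CH2Cl2, −40 °C; then Ac2O, Et3N, DMAP (cat.), −40 → 0 °C
Reagents that add atoms: isobutyryl chloride CC(C)C(Cl)=O; acetic anhydride CC(=O)OC(C)=O
Why: Kinetic acylation (nucleophilic acyl substitution) in which the C5 hydroxyl, remote from the ring methyl, is the less hindered one and takes the bulkier isobutyryl group, and the C4 hydroxyl is then capped as the acetate in the same flask before acyl migration can occur.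

Step 7
Reactants: 11 (1S,6R)-6-acetoxy-5-methylcyclohexa-2,4-dien-1-yl 2-methylpropanoate
Product: 13 (1S,2S,3S,6S)-2-acetoxy-1-methyl-7-oxabicyclo[4.1.0]hept-4-en-3-yl 2-methylpropanoate (2α,3α-epoxide with C1=C6 alkene), via endoperoxide 12 (not isolated)
Conditions: O2, meso-tetraphenylporphyrin (0.5 mol %), white LEDs, CH2Cl2, −40 °C; then Ar purge, PPh3 (1.05 equiv), −40 → 0 °C
Reagents that add atoms: dioxygen O=O (one oxygen atom stays; triphenylphosphine removes the other)
Why: Singlet-oxygen [4+2] cycloaddition occurs on the diene face opposite the two acyloxy groups (the C4 acetate is pseudo-axial because of allylic strain with the C3 methyl), and triphenylphosphine then attacks the less hindered peroxide oxygen on C6 so that the C3 alkoxide closes the oxirane by syn-SN2' displacement of Ph3P=O, which places the C3 oxygen on the α face and the alkene at C1=C6.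

Step 8
Reactants: 8 (3S,5S)-2-bromo-6-methylhept-1-ene-3,5,6-triol; 13 the 2α,3α-epoxy-1(6)-ene diester (1.5 equiv)
Product: 14 (3S,4S,5S,6R,8S,10S)-4-acetoxy-3,8,10,11-tetrahydroxy-5-isobutyryloxybisabola-1,7(14)-diene (3α-OH and 6β-side chain)
Conditions: NiBr2·MeOCH2CH2OMe (10 mol %), 4,4'-di-tert-butyl-2,2'-bipyridine (12 mol %), nBu4NBF4, DMA, undivided cell, Zn anode, carbon-felt cathode, 5 mA, 2.2 F per mol of 8, 0 °C; pH 7 buffer
Reagents that add atoms: none
Why: Proposed new method: a nickel-catalysed electroreductive cross-electrophile coupling of an alkenyl bromide with a cyclic 1,3-diene monoepoxide with net anti-SN2' stereochemistry; cathodically formed zerovalent nickel inserts into the C–Br bond of 8, the divalent alkenylnickel bromide is reduced to monovalent alkenylnickel, this ionises the allylic C2–O bond of 13 from the β face (opposite the epoxide oxygen, assisted by Zn2+ from the anode), and the trivalent alkenyl(η3-cyclohexenyl)nickel, which has no syn β-hydrogen, reductively eliminates inner-sphere at the less hindered allyl terminus C6 (C2 is neopentyl-like), so C7 arrives on the β face and C6 is set by the epoxide while the oxygen stays on C3; the closest known reaction types are nickel-catalysed reductive couplings of alkenyl bromides with allylic acetates and of aryl halides with epoxides, and the anti-SN2' alkenylation of cyclic vinyl epoxides by alkenylcuprates or by alkenylstannanes under palladium catalysis.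

Step 9
Reactants: 14 the C3 tertiary alcohol with free C8, C10 and C11 hydroxyls
Product: 15 (3S,4S,5S,6R,8S,10S)-4-acetoxy-3,11-dihydroxy-5,8,10-tris(isobutyryloxy)bisabola-1,7(14)-diene
Conditions: (iPrCO)2O (2.6 equiv), DMAP (0.1 equiv), pyridine, CH2Cl2, 0 → 20 °C
Reagents that add atoms: isobutyric anhydride CC(C)C(=O)OC(=O)C(C)C
Why: DMAP-catalysed acylation esterifies the two secondary hydroxyls (C8 and C10) while the two tertiary hydroxyls (C3 and C11) do not react with the hindered anhydride, which is why acylation is done before the ring oxygen is moved to the secondary C1 position.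

Step 10
Reactants: 15 the C3 tertiary allylic alcohol
Product: 16 (1R,4R,5S,6S,8S,10S)-4-acetoxy-1,11-dihydroxy-5,8,10-tris(isobutyryloxy)bisabola-2,7(14)-diene (1α-OH)
Conditions: Ph3SiOReO3 (5 mol %), Et2O, −20 → 0 °C
Reagents that add atoms: none
Why: Rhenium-oxo-catalysed 1,3-transposition of an allylic alcohol, in which the allyl perrhenate undergoes a [3,3]-sigmatropic shift that is necessarily suprafacial on the ring, so oxygen is relayed from the α face of C3 to the α face of C1, and the equilibrium favours the secondary alcohol with the trisubstituted alkene; this sets C1.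

Step 11
Reactants: 16 the 1α-allylic alcohol
Product: 17 CNP0324717.1, (1S,2S,3S,4S,5S,6S,8S,10S)-4-acetoxy-2,3-epoxy-1,11-dihydroxy-5,8,10-tris(isobutyryloxy)bisabol-7(14)-ene
Conditions: tBuOOH (1.5 equiv, decane), VO(acac)2 (5 mol %), CH2Cl2, 0 °C
Reagents that add atoms: tert-butyl hydroperoxide CC(C)(C)OO
Why: Vanadium-catalysed hydroxyl-directed epoxidation, in which the vanadate ester of the C1 hydroxyl delivers oxygen to the syn (α) face of the adjacent trisubstituted alkene far faster than to the non-allylic 1,1-disubstituted C7=C14 alkene, which sets C2 and C3.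

**Compound list**

1 | L-malic acid, (S)-2-hydroxybutanedioic acid | OC(=O)C[C@H](O)C(=O)O | starting material
2 | (S)-2-(2,2-dimethyl-5-oxo-1,3-dioxolan-4-yl)acetic acid | OC(=O)C[C@@H]1OC(C)(C)OC1=O | intermediate
3 | (S)-3,4-dihydroxy-4-methylpentanoic acid | OC(=O)C[C@H](O)C(C)(C)O | intermediate (not isolated)
4 | (S)-4-hydroxy-5,5-dimethyloxolan-2-one | O=C1C[C@H](O)C(C)(C)O1 | intermediate
5 | (S)-5,6-dihydroxy-6-methylhept-1-yn-3-one | C#CC(=O)C[C@H](O)C(C)(C)O | intermediate
6 | (3S,5S)-6-methylhept-1-yne-3,5,6-triol | C#C[C@@H](O)C[C@H](O)C(C)(C)O | intermediate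
7 | (3S,5S)-6-methyl-2-(tributylstannyl)hept-1-ene-3,5,6-triol | C=C([Sn](CCCC)(CCCC)CCCC)[C@@H](O)C[C@H](O)C(C)(C)O | intermediate (not isolated)
8 | (3S,5S)-2-bromo-6-methylhept-1-ene-3,5,6-triol | C=C(Br)[C@@H](O)C[C@H](O)C(C)(C)O | intermediate
9 | (1S,2R)-3-methylcyclohexa-3,5-diene-1,2-diol (toluene cis-dihydrodiol) | CC1=CC=C[C@H](O)[C@@H]1O | starting material
10 | (1S,6R)-6-hydroxy-5-methylcyclohexa-2,4-dien-1-yl 2-methylpropanoate | CC1=CC=C[C@H](OC(=O)C(C)C)[C@@H]1O | intermediate (not isolated)
11 | (1S,6R)-6-acetoxy-5-methylcyclohexa-2,4-dien-1-yl 2-methylpropanoate | CC1=CC=C[C@H](OC(=O)C(C)C)[C@@H]1OC(C)=O | intermediate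
12 | (1S,4R,7S,8R)-7-acetoxy-1-methyl-2,3-dioxabicyclo[2.2.2]oct-5-en-8-yl 2-methylpropanoate (peroxide bridge on the α face, anti to both esters) | [C@H]12C=C[C@](C)(OO1)[C@@H](OC(C)=O)[C@H]2OC(=O)C(C)C | intermediate (not isolated)
13 | (1S,2S,3S,6S)-2-acetoxy-1-methyl-7-oxabicyclo[4.1.0]hept-4-en-3-yl 2-methylpropanoate (2α,3α-epoxide, C1=C6 alkene) | C1=C[C@@H]2O[C@]2(C)[C@@H](OC(C)=O)[C@H]1OC(=O)C(C)C | intermediate
14 | (3S,4S,5S,6R,8S,10S)-4-acetoxy-3,8,10,11-tetrahydroxy-5-isobutyryloxybisabola-1,7(14)-diene | C=C([C@H]1C=C[C@](C)(O)[C@@H](OC(C)=O)[C@H]1OC(=O)C(C)C)[C@H](C[C@H](O)C(C)(C)O)O | intermediate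
15 | (3S,4S,5S,6R,8S,10S)-4-acetoxy-3,11-dihydroxy-5,8,10-tris(isobutyryloxy)bisabola-1,7(14)-diene | C=C([C@H]1C=C[C@](C)(O)[C@@H](OC(C)=O)[C@H]1OC(=O)C(C)C)[C@H](C[C@H](OC(=O)C(C)C)C(C)(C)O)OC(=O)C(C)C | intermediate
16 | (1R,4R,5S,6S,8S,10S)-4-acetoxy-1,11-dihydroxy-5,8,10-tris(isobutyryloxy)bisabola-2,7(14)-diene | C=C([C@H]1[C@H](O)C=C(C)[C@@H](OC(C)=O)[C@H]1OC(=O)C(C)C)[C@H](C[C@H](OC(=O)C(C)C)C(C)(C)O)OC(=O)C(C)C | intermediate
17 | CNP0324717.1, (1S,2S,3S,4S,5S,6S,8S,10S)-4-acetoxy-2,3-epoxy-1,11-dihydroxy-5,8,10-tris(isobutyryloxy)bisabol-7(14)-ene | C=C([C@H]1[C@H](O)[C@@H]2O[C@]2(C)[C@@H](OC(C)=O)[C@H]1OC(=O)C(C)C)[C@H](C[C@H](OC(=O)C(C)C)C(C)(C)O)OC(=O)C(C)C | target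

**Step count and risks**

Total step count: 11. Longest linear sequence: 9 (steps 1–5, then 8–11); the ring branch is 2 steps (6–7). Compound 2 is also sold as such; buying it would remove step 1.

Three steps most likely to fail:

Step 8 (the proposed new coupling). Risks are homocoupling of 8, isomerisation of the vinyl epoxide by zerovalent nickel, the 1,2-regioisomer (attack at C2), loss of stereospecificity if bromide opens the epoxide before nickel does, and scrambling of the neighbouring esters by the C3 alkoxide. The fallback uses known chemistry; it sets out from 6 and 13 and comes back at 14. The hydrostannation of step 5 is stopped before bromination and the alkenylstannane 7 is isolated. Compounds 7 and 13 are then joined with PdCl2(MeCN)2 (5 mol %) in DMF/H2O at 20 °C. This is the established palladium-catalysed 1,4-coupling of alkenylstannanes with cyclic 1,3-diene monoepoxides: zerovalent palladium ionises the epoxide with inversion, the alkenyl group moves from tin to palladium, and reductive elimination with retention at the distal allyl terminus gives the same trans-1,4 product 14 (no new compound, F0).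

Step 10 (allylic transposition). Risks are ionisation to an allyl cation with loss of face fidelity, or elimination and aromatisation with loss of the C4/C5 esters. The fallback sets out from 15 and comes back at 16. Oxidative 1,3-transposition with pyridinium chlorochromate, C5H5NH[CrO3Cl], in CH2Cl2 (Babler–Dauben) gives the transposed enone F1. Luche reduction (NaBH4, CeCl3·7H2O, MeOH, −78 °C) is expected to deliver hydride from the open α face and give the 1β-alcohol F2. Mitsunobu inversion with chloroacetic acid (PPh3, diisopropyl azodicarboxylate, toluene, 0 °C) gives the 1α-chloroacetate F3. Thiourea with NaHCO3 in EtOH then removes the chloroacetate selectively in the presence of the acetate and isobutyrates to give 16.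

Step 7 (photooxygenation and deoxygenation). Risks are incomplete anti-selectivity of the cycloaddition with a diester rather than an acetonide, and phosphine attack on the wrong peroxide oxygen, which would give the regioisomeric epoxide. The fallback sets out from 11 and comes back at 13. Direct oxygen-atom transfer with dimethyldioxirane (1.05 equiv, acetone, −20 °C) epoxidises the more electron-rich trisubstituted C2=C3 bond anti to the pseudo-axial C4 acetate and gives 13 in one operation without a peroxide intermediate (no new compound, F0).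

Further compounds
F0 | step 8 | none | none
F1 | step 10 | 4β-acetoxy-11-hydroxy-5β,8,10-tris(isobutyryloxy)bisabola-2,7(14)-dien-1-one (other centres as in 16) | C=C([C@H]1C(=O)C=C(C)[C@@H](OC(C)=O)[C@H]1OC(=O)C(C)C)[C@H](C[C@H](OC(=O)C(C)C)C(C)(C)O)OC(=O)C(C)C
F2 | step 10 | 1-epi-16, the 1β-alcohol | C=C([C@H]1[C@@H](O)C=C(C)[C@@H](OC(C)=O)[C@H]1OC(=O)C(C)C)[C@H](C[C@H](OC(=O)C(C)C)C(C)(C)O)OC(=O)C(C)C
F3 | step 10 | 1α-chloroacetate of 16 | C=C([C@H]1[C@H](OC(=O)CCl)C=C(C)[C@@H](OC(C)=O)[C@H]1OC(=O)C(C)C)[C@H](C[C@H](OC(=O)C(C)C)C(C)(C)O)OC(=O)C(C)C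
F0 | step 7 | none | none
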